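Commit to one number for this flask, the excess in the product, and read it from the losses of the two substrates.

| flask | left-handed substrate | right-handed substrate | reagent | free catalyst | remark | time |
|---|---|---|---|---|---|---|
| spring | 10 mM | 10 mM | 12 mM | 0.50 mM | the very flask that is asked about, followed so far |  |
| flask | 10 mM | 10 mM | 12.0 mM | 0.50 mM |  | 10 min |

spring run (percent of the left-handed substrate and right-handed substrate together charged)

| time / s | left-handed substrate / % | right-handed substrate / % | left-handed product / % |
|---|---|---|---|
| 15.0 | 49.0 | 45.7 | 0.8 |
| 30.0 | 49.3 | 44.0 | 1.1 |
| 50.0 | 48.0 | 41.7 | 0.5 |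
| 60.0 | 48.6 | 40.8 | 1.7 |
| 80.0 | 47.8 | 39.6 | 1.8 |
| 90.0 | 47.7 | 39.1 | 1.9 |
| 120 | 47.1 | 37.6 | 2.3 |

(scatter of a reading: 0.3 percentage points)

* part of the left-handed substrate and right-handed substrate charged together that has reacted at 10 min
* excess of left-handed product over right-handed product in the product at 10 min
* excess of right-handed substrate over left-handed substrate among what is left of the two at 10 min

- free catalyst is single-handed; left-handed substrate and right-handed substrate are mirror images of each other, charged as a racemate, each of them at the stated concentration
- an excess is the difference of the two amounts in percent of their sum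
- an excess is below zero if the other one leads

The ladder of rates starts at the first reading: by 15.0 s the right-handed substrate has lost 4.3 percentage points of the charge. On the last rung seen, it loses 1.5 points in 30.0 s, a far lower pace. The catalyst charge is 2.50% of the substrate charge, less than the 12 points of right-handed substrate gone at 120 s, so the losses are read mainly as product.

Single readings scatter, so the curve is replaced by its mean. Pooled losses up to 60.0 s are 5.1 points left-handed and 28 points right-handed; later ones are 7.4 points and 34 points. The early excess is −69.2% and the late one −64.3%, so the mean errs by a few points. Hence the split, the left-handed loss minus the right-handed loss over their sum, pooled over every reading, is −66.2%, and it is carried to 10 min as eP of this kinetic resolution. This reckoning commits to eP and leaves c and eS open.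

The forecast gave c 29%, eP 62% and eS −25%, on the grounds that “The right-handed substrate reacts faster”, and its eP differs in sign from the split.

At 10 min the flask gives c 24.3%, eP −65.3% and eS −9.14%, so the split lies 0.9 points from eP.

    left-handed substrate ⇌ right-handed substrate (k = 9.10 × 10⁻⁴ s⁻¹)
    2 reagent → self-condensation product (k = 0.490 M⁻¹ s⁻¹)
    reagent + catalyst intermediate A → free catalyst + left-handed product (k = 16.0 M⁻¹ s⁻¹)
    free catalyst + left-handed substrate ⇌ catalyst intermediate A (K = 44.0 M⁻¹, k = 100 M⁻¹ s⁻¹)
    reagent + catalyst intermediate B → free catalyst + right-handed product (k = 8.00 M⁻¹ s⁻¹)
    2 free catalyst → spent catalyst (k = 23.0 M⁻¹ s⁻¹)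
    free catalyst + right-handed substrate ⇌ catalyst intermediate B (K = 500 M⁻¹, k = 550 M⁻¹ s⁻¹)

In this flask the right-handed product leads mainly because catalyst intermediate A falls back to free catalyst and left-handed substrate: the same flask without that back reaction gives eP 64.2%. A neighbour flask charged with 7.2 mM of reagent has reacted to 18.6% at 10 min and gives eP −66.5%, 0.30 points away from the split.

The data are simulated from invented constants.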